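**Plan**

1. The target is achiral. A central butanoylphloroglucinol (ring B) is joined through two CH2 bridges to identical outer rings A and C, numbered C1' (bridge), C2' (OH), C3' (butanoyl), C4' (OH), C5' (methyl), C6' (OMe).
2. Retrosynthesis: first the seven O–benzyl bonds and the three aryl–C(=O) bonds are cut (C3' of rings A and C, the free carbon of ring B). Then, in each outer ring, C1'–C2' and C5'–C6' are cut (C2'–C3' is broken and remade in the same step), giving bis(methoxyalkyne) 10 and two molecules of cyclobutenone 16. Last, the two CH2–C(sp) bonds of 10 are cut to bis(bromomethyl)arene 5 and methoxyethyne 8.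
3. The feature that allows this is the pattern of rings A and C: three meta-related oxygens at C2', C4' and C6', with the methoxy carbon C6' lying between the bridge carbon C1' and the methyl carbon C5'. A 1-methoxyalkyne supplies C1' and C6', a 3-alkoxy-2-methylcyclobutenone supplies C2' to C5', and the three oxygens arrive differently capped (OH, OBn, OMe).
4. Forward: ring B comes from phloroglucinol and is carried as its tribenzyl ether; rings A and C are formed together in one two-fold benzannulation; three-fold butanoylation and one hydrogenolysis finish the route.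
5. Stereochemistry: there is no stereocentre to set. The only stereogenic carbons are the transient quaternary carbons of the vinylcyclobutenone intermediates, which vanish on aromatisation.

Key step: step 10

Remark: the oxygen that becomes the C4' hydroxyl enters as a benzyl ether, so that every group removed at the end is benzyl and the two C6' methyl ethers cannot be touched.

**Route**

Step 1
Reactants: 1 phloroglucinol
Product: 2 2,4,6-trihydroxybenzene-1,3-dicarbaldehyde
Conditions: POCl3 (2.3 equiv), DMF (2.3 equiv), 1,4-dioxane, 0 °C to rt; then H2O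
Reagents that add atoms: N,N-dimethylformamide CN(C)C=O; water O
Why: Vilsmeier–Haack formylation: phloroglucinol is nucleophilic enough to take two chloroiminium ions at ring carbons, and the limited amount of reagent together with the deactivation by two iminium groups should stop the reaction at the dialdehyde, which is freed on aqueous hydrolysis.

Step 2
Reactants: 2 2,4,6-trihydroxybenzene-1,3-dicarbaldehyde
Product: 3 2,4,6-tris(benzyloxy)benzene-1,3-dicarbaldehyde
Conditions: BnBr, K2CO3, DMF, 60 °C
Reagents that add atoms: benzyl bromide BrCc1ccccc1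
Why: Williamson etherification in DMF; the two formyl groups lower the carbon nucleophilicity of the ring, so the three phenoxides should react at oxygen.

Step 3
Reactants: 3 2,4,6-tris(benzyloxy)benzene-1,3-dicarbaldehyde
Product: 4 [2,4,6-tris(benzyloxy)-1,3-phenylene]dimethanol
Conditions: NaBH4, THF/MeOH, 0 °C
Reagents that add atoms: none
Why: Borohydride reduction of aryl aldehydes to benzylic alcohols; the benzyl ethers are inert and no acid is present that could ionise the electron-rich benzylic alcohols.

Step 4
Reactants: 4 [2,4,6-tris(benzyloxy)-1,3-phenylene]dimethanol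
Product: 5 1,3,5-tris(benzyloxy)-2,4-bis(bromomethyl)benzene
Conditions: CBr4, PPh3, CH2Cl2, 0 °C; rapid filtration, used at once
Reagents that add atoms: tetrabromomethane BrC(Br)(Br)Br
Why: Appel reaction, chosen because it runs without acid, so the doubly ortho-alkoxylated benzylic bromides should form without ionising; 5 is not chromatographed.

Step 5
Reactants: 6 2-chloro-1,1-dimethoxyethane (chloroacetaldehyde dimethyl acetal)
Product: 8 methoxyethyne, via sodium methoxyacetylide 7 (not isolated)
Conditions: NaNH2 (3 equiv), liquid NH3, −33 °C; cold satd aq NaCl; distilled into THF at −78 °C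
Reagents that add atoms: none
Why: Double elimination from an α-chloroacetal with NaNH2 (loss of methanol, then of HCl) is the standard preparation of 1-alkoxyalkynes; protonation and distillation separate the volatile ynol ether from ammonia and salts, so that no amine reaches the next step.

Step 6
Reactants: 5 1,3,5-tris(benzyloxy)-2,4-bis(bromomethyl)benzene; 8 methoxyethyne
Product: 10 1,3,5-tris(benzyloxy)-2,4-bis(3-methoxyprop-2-yn-1-yl)benzene, via lithium methoxyacetylide 9 (not isolated)
Conditions: 8 (3 equiv), n-BuLi, THF, −78 °C; then DMPU, 5, −78 to 0 °C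
Reagents that add atoms: none
Why: SN2 alkylation of a lithium alkoxyacetylide by a reactive benzylic bromide in THF/DMPU, a standard route to 1-alkoxy-1-alkynes; low temperature and the absence of amines or stronger bases should keep the propargylic CH2 groups from isomerising to allenes.

Step 7
Reactants: 11 1-ethoxyprop-1-yne; 12 trichloroacetyl chloride
Product: 14 4,4-dichloro-3-ethoxy-2-methylcyclobut-2-en-1-one, via dichloroketene 13 (not isolated)
Conditions: Zn–Cu couple, Et2O/1,2-dimethoxyethane, slow addition of 12, rt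
Reagents that add atoms: none
Why: Ketene–alkyne [2+2] cycloaddition: dichloroketene, made by zinc dechlorination of 12, bonds through its carbonyl carbon to the nucleophilic methyl-bearing carbon of the ynol ether, which fixes the 3-ethoxy-2-methyl pattern.

Step 8
Reactants: 14 4,4-dichloro-3-ethoxy-2-methylcyclobut-2-en-1-one
Product: 15 3-ethoxy-2-methylcyclobut-2-en-1-one
Conditions: Zn dust, AcOH, TMEDA, EtOH, 0 °C to rt
Reagents that add atoms: none
Why: Reductive dechlorination of an α,α-dichloroketone with zinc in buffered acetic acid, the usual second stage of the dichloroketene route to cyclobutenones; the vinylogous ester is not reduced.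

Step 9
Reactants: 15 3-ethoxy-2-methylcyclobut-2-en-1-one
Product: 16 3-(benzyloxy)-2-methylcyclobut-2-en-1-one
Conditions: BnOH (3 equiv), TsOH·H2O (cat.), PhMe, 35 °C, reduced pressure
Reagents that add atoms: benzyl alcohol OCc1ccccc1
Why: Acid-catalysed vinylogous transesterification (addition–elimination at C3 of a β-alkoxy enone), driven by removing ethanol and run far below the temperature at which the ring opens, so that benzyl alcohol cannot trap a vinylketene.

Step 10
Reactants: 10 1,3,5-tris(benzyloxy)-2,4-bis(3-methoxyprop-2-yn-1-yl)benzene; 16 3-(benzyloxy)-2-methylcyclobut-2-en-1-one (two molecules per molecule of 10, used in excess)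
Product: 21 1,3,5-tris(benzyloxy)-2,4-bis{[4-(benzyloxy)-2-hydroxy-6-methoxy-5-methylphenyl]methyl}benzene, via vinylketene 17 (not isolated), via bis(vinylcyclobutenone) 18 (not isolated), via bis(dienylketene) 19 (not isolated), via bis(cyclohexadienone) 20 (not isolated)
Conditions: 16 (3 equiv), PhMe, sealed tube, 80 °C then 120 °C; crude product stirred with K2CO3, MeOH, rt
Reagents that add atoms: none
Why: Danheiser benzannulation: cyclobutenone 16 opens thermally (4π, conrotatory) to vinylketene 17, whose carbonyl carbon is attacked by the nucleophilic β-carbon of each methoxyalkyne of 10 in a regioselective [2+2] cycloaddition that forms C1'–C2' and C5'–C6' and gives bis(vinylcyclobutenone) 18. A second 4π opening gives bis(dienylketene) 19, and rings A and C each close by thermal 6π (disrotatory) electrocyclisation that remakes C2'–C3', the resulting cyclohexadienone 20 tautomerising to the phenol. The closest known reaction type is the thermal benzannulation of cyclobutenones with 1-alkoxy- and 1-siloxyalkynes to give resorcinol monoethers; here the vinylketene carries one more oxygen, and two alkynes of one molecule react independently because ring B insulates them. No stereocentre results, since the quaternary carbons of 18 are lost on aromatisation. The step needs regioselectivity in the ketene–alkyne addition, which the polarised ynol ether secures (its oxygen-bearing carbon bonds to the ketene α-carbon), so the ketene oxygen ends as the free C2' hydroxyl, the alkyne methoxyl sits at C6' next to the bridge and the benzyloxy group at C4'. A methyl ynol ether is used because, unlike an ethyl one, it cannot lose an alkene by retro-ene reaction at the temperature needed; the basic methanol treatment frees any phenol that was acylated by excess ketene.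

Step 11
Reactants: 21 1,3,5-tris(benzyloxy)-2,4-bis{[4-(benzyloxy)-2-hydroxy-6-methoxy-5-methylphenyl]methyl}benzene
Product: 22 1,3,5-tris(benzyloxy)-2,4-bis{[2,4-bis(benzyloxy)-6-methoxy-5-methylphenyl]methyl}benzene
Conditions: BnBr, K2CO3, DMF, 40 °C
Reagents that add atoms: benzyl bromide BrCc1ccccc1
Why: Williamson etherification of the two new phenols, which removes the only O–H groups so that the next step can acylate carbon only.

Step 12
Reactants: 22 1,3,5-tris(benzyloxy)-2,4-bis{[2,4-bis(benzyloxy)-6-methoxy-5-methylphenyl]methyl}benzene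
Product: 23 1-{2,4,6-tris(benzyloxy)-3,5-bis{[2,4-bis(benzyloxy)-3-butanoyl-6-methoxy-5-methylphenyl]methyl}phenyl}butan-1-one
Conditions: PrCO2H, (CF3CO)2O, CH2Cl2, 0 °C to rt
Reagents that add atoms: butanoic acid CCCC(=O)O
Why: Friedel–Crafts acylation with the mixed butanoic trifluoroacetic anhydride formed in the flask: the three remaining aryl C–H positions (C3' of rings A and C and the free carbon of ring B) each lie ortho, ortho and para to alkoxy groups, as in a 1,3,5-trialkoxybenzene, and the absence of a metal Lewis acid should leave the benzyl ethers in place.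

Step 13
Reactants: 23 1-{2,4,6-tris(benzyloxy)-3,5-bis{[2,4-bis(benzyloxy)-3-butanoyl-6-methoxy-5-methylphenyl]methyl}phenyl}butan-1-one
Product: 24 1-{3,5-bis[(3-butanoyl-2,4-dihydroxy-6-methoxy-5-methylphenyl)methyl]-2,4,6-trihydroxyphenyl}butan-1-one (CNP0264591.0)
Conditions: H2 (1 atm), 10% Pd/C, EtOAc/MeOH, rt
Reagents that add atoms: none
Why: Catalytic hydrogenolysis should cleave all seven benzyl ethers, while the methyl ethers, the hydrogen-bonded aryl ketones and the diarylmethane bridges are inert under these mild conditions, so both C6' methoxyls are kept by construction.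

**Compound list**

1 | phloroglucinol (benzene-1,3,5-triol) | Oc1cc(O)cc(O)c1 | starting material
2 | 2,4,6-trihydroxybenzene-1,3-dicarbaldehyde | O=Cc1c(O)cc(O)c(C=O)c1O | intermediate
3 | 2,4,6-tris(benzyloxy)benzene-1,3-dicarbaldehyde | O=Cc1c(OCc2ccccc2)cc(OCc2ccccc2)c(C=O)c1OCc1ccccc1 | intermediate
4 | [2,4,6-tris(benzyloxy)-1,3-phenylene]dimethanol | OCc1c(OCc2ccccc2)cc(OCc2ccccc2)c(CO)c1OCc1ccccc1 | intermediate
5 | 1,3,5-tris(benzyloxy)-2,4-bis(bromomethyl)benzene | BrCc1c(OCc2ccccc2)cc(OCc2ccccc2)c(CBr)c1OCc1ccccc1 | intermediate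
6 | 2-chloro-1,1-dimethoxyethane | COC(CCl)OC | starting material
7 | sodium methoxyacetylide | [Na]C#COC | intermediate
8 | methoxyethyne | COC#C | intermediate
9 | lithium methoxyacetylide | [Li]C#COC | intermediate
10 | 1,3,5-tris(benzyloxy)-2,4-bis(3-methoxyprop-2-yn-1-yl)benzene | COC#CCc1c(OCc2ccccc2)cc(OCc2ccccc2)c(CC#COC)c1OCc1ccccc1 | intermediate
11 | 1-ethoxyprop-1-yne | CCOC#CC | starting material
12 | trichloroacetyl chloride | O=C(Cl)C(Cl)(Cl)Cl | starting material
13 | dichloroketene | O=C=C(Cl)Cl | intermediate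
14 | 4,4-dichloro-3-ethoxy-2-methylcyclobut-2-en-1-one | CCOC1=C(C)C(=O)C1(Cl)Cl | intermediate
15 | 3-ethoxy-2-methylcyclobut-2-en-1-one | CCOC1=C(C)C(=O)C1 | intermediate
16 | 3-(benzyloxy)-2-methylcyclobut-2-en-1-one | CC1=C(OCc2ccccc2)CC1=O | intermediate
17 | 3-(benzyloxy)-2-methylbuta-1,3-dien-1-one (vinylketene) | C=C(OCc1ccccc1)C(C)=C=O | intermediate
18 | 2,2'-{[2,4,6-tris(benzyloxy)-1,3-phenylene]bis(methylene)}bis{4-[1-(benzyloxy)ethenyl]-3-methoxy-4-methylcyclobut-2-en-1-one} (mixture of diastereomers) | COC1=C(Cc2c(OCc3ccccc3)cc(OCc3ccccc3)c(CC3=C(OC)C(C)(C(=C)OCc4ccccc4)C3=O)c2OCc2ccccc2)C(=O)C1(C)C(=C)OCc1ccccc1 | intermediate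
19 | 2,2'-{[2,4,6-tris(benzyloxy)-1,3-phenylene]bis(methylene)}bis[5-(benzyloxy)-3-methoxy-4-methylhexa-1,3,5-trien-1-one] | O=C=C(Cc1c(OCc2ccccc2)cc(OCc2ccccc2)c(CC(=C=O)C(OC)=C(C)C(=C)OCc2ccccc2)c1OCc1ccccc1)C(OC)=C(C)C(=C)OCc1ccccc1 | intermediate
20 | 2,2'-{[2,4,6-tris(benzyloxy)-1,3-phenylene]bis(methylene)}bis[5-(benzyloxy)-3-methoxy-4-methylcyclohexa-2,4-dien-1-one] | COC1=C(Cc2c(OCc3ccccc3)cc(OCc3ccccc3)c(CC3=C(OC)C(C)=C(OCc4ccccc4)CC3=O)c2OCc2ccccc2)C(=O)CC(OCc2ccccc2)=C1C | intermediate
21 | 1,3,5-tris(benzyloxy)-2,4-bis{[4-(benzyloxy)-2-hydroxy-6-methoxy-5-methylphenyl]methyl}benzene | COc1c(C)c(OCc2ccccc2)cc(O)c1Cc1c(OCc2ccccc2)cc(OCc2ccccc2)c(Cc2c(O)cc(OCc3ccccc3)c(C)c2OC)c1OCc1ccccc1 | intermediate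
22 | 1,3,5-tris(benzyloxy)-2,4-bis{[2,4-bis(benzyloxy)-6-methoxy-5-methylphenyl]methyl}benzene | COc1c(C)c(OCc2ccccc2)cc(OCc2ccccc2)c1Cc1c(OCc2ccccc2)cc(OCc2ccccc2)c(Cc2c(OCc3ccccc3)cc(OCc3ccccc3)c(C)c2OC)c1OCc1ccccc1 | intermediate
23 | 1-{2,4,6-tris(benzyloxy)-3,5-bis{[2,4-bis(benzyloxy)-3-butanoyl-6-methoxy-5-methylphenyl]methyl}phenyl}butan-1-one | CCCC(=O)c1c(OCc2ccccc2)c(Cc2c(OCc3ccccc3)c(C(=O)CCC)c(OCc3ccccc3)c(C)c2OC)c(OCc2ccccc2)c(Cc2c(OCc3ccccc3)c(C(=O)CCC)c(OCc3ccccc3)c(C)c2OC)c1OCc1ccccc1 | intermediate
24 | 1-{3,5-bis[(3-butanoyl-2,4-dihydroxy-6-methoxy-5-methylphenyl)methyl]-2,4,6-trihydroxyphenyl}butan-1-one | CCCC(=O)c1c(O)c(Cc2c(O)c(C(=O)CCC)c(O)c(C)c2OC)c(O)c(Cc2c(O)c(C(=O)CCC)c(O)c(C)c2OC)c1O | target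

**Step count and risks**

Total step count: 13. Longest linear sequence: 9 steps (steps 1, 2, 3, 4, 6, 10, 11, 12, 13).

Steps most likely to fail:

1. Step 10. The vinylogous-ester cyclobutenone may open only at a temperature at which the ynol ether termini isomerise or oligomerise, and the vinylketene may dimerise faster than it is captured, so that the second annulation stalls after one ring has formed. The fallback gives up ring construction and sets out from diol 4. Acid-catalysed Friedel–Crafts benzylation (TsOH·H2O cat., CH2Cl2/MeNO2, 0 °C) of two equivalents of the commercially available phenol 1-(2,6-dihydroxy-4-methoxy-3-methylphenyl)butan-1-one F1 should give 1,1'-{[2,4,6-tris(benzyloxy)-1,3-phenylene]bis[methylene(2,4-dihydroxy-6-methoxy-5-methyl-3,1-phenylene)]}di(butan-1-one) F2. The single free ring carbon of F1 lies between its methoxy and hydroxy groups and corresponds to C1'. Hydrogenolysis (H2, 10% Pd/C, EtOAc) should then give 1,1'-{(2,4,6-trihydroxy-1,3-phenylene)bis[methylene(2,4-dihydroxy-6-methoxy-5-methyl-3,1-phenylene)]}di(butan-1-one) F3. Friedel–Crafts C-butanoylation of the one unsubstituted carbon of ring B (butanoyl chloride, AlCl3, PhNO2, rt) comes back to the route at target 24.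

2. Step 6. The doubly ortho-alkoxylated benzylic bromide may ionise and condense with the free ring position of another molecule before the acetylide attacks, and the basic medium may shift the new propargylic CH2 groups to allenyl ethers. The fallback avoids any benzylic halide and sets out from dialdehyde 3. Horner–Wadsworth–Emmons olefination (trimethyl phosphonoacetate, NaH, THF) should give dimethyl (2E,2'E)-3,3'-[2,4,6-tris(benzyloxy)-1,3-phenylene]bis(prop-2-enoate) F4. Conjugate reduction (NaBH4, NiCl2·6H2O, MeOH, 0 °C) should give dimethyl 3,3'-[2,4,6-tris(benzyloxy)-1,3-phenylene]dipropanoate F5. Enolisation and O-phosphorylation (LiN(i-Pr)2, ClP(O)(OEt)2, THF/DMPU, −78 °C) should give the bis(ketene acetal phosphate) [2,4,6-tris(benzyloxy)-1,3-phenylene]bis(1-methoxyprop-1-ene-3,1-diyl) tetraethyl bis(phosphate) F6. Base-induced elimination of diethyl phosphate (t-BuLi, THF, −78 °C), the known conversion of esters into 1-alkoxyalkynes, comes back to the route at 10.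

3. Step 12. The acidic acylating medium may remove benzyl groups, which can then re-attach at carbon, or may cut the diarylmethane links before all three hindered positions are acylated. The fallback replaces electrophilic acylation by an organolithium route and sets out from 22. Three-fold bromination at the only free aryl carbons (N-bromosuccinimide, MeCN/CH2Cl2, 0 °C) should give 1,3,5-tris(benzyloxy)-2-bromo-4,6-bis{[2,4-bis(benzyloxy)-3-bromo-6-methoxy-5-methylphenyl]methyl}benzene F7. Bromine–lithium exchange (t-BuLi, THF, −78 °C) and acylation of the three aryllithium sites with N-methoxy-N-methylbutanamide comes back to the route at 23.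

**Further compounds**

F1 | step 10 | 1-(2,6-dihydroxy-4-methoxy-3-methylphenyl)butan-1-one | CCCC(=O)c1c(O)c(C)c(OC)cc1O
F2 | step 10 | 1,1'-{[2,4,6-tris(benzyloxy)-1,3-phenylene]bis[methylene(2,4-dihydroxy-6-methoxy-5-methyl-3,1-phenylene)]}di(butan-1-one) | CCCC(=O)c1c(O)c(C)c(OC)c(Cc2c(OCc3ccccc3)cc(OCc3ccccc3)c(Cc3c(O)c(C(=O)CCC)c(O)c(C)c3OC)c2OCc2ccccc2)c1O
F3 | step 10 | 1,1'-{(2,4,6-trihydroxy-1,3-phenylene)bis[methylene(2,4-dihydroxy-6-methoxy-5-methyl-3,1-phenylene)]}di(butan-1-one) | CCCC(=O)c1c(O)c(C)c(OC)c(Cc2c(O)cc(O)c(Cc3c(O)c(C(=O)CCC)c(O)c(C)c3OC)c2O)c1O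
F4 | step 6 | dimethyl (2E,2'E)-3,3'-[2,4,6-tris(benzyloxy)-1,3-phenylene]bis(prop-2-enoate) | COC(=O)/C=C/c1c(OCc2ccccc2)cc(OCc2ccccc2)c(/C=C/C(=O)OC)c1OCc1ccccc1
F5 | step 6 | dimethyl 3,3'-[2,4,6-tris(benzyloxy)-1,3-phenylene]dipropanoate | COC(=O)CCc1c(OCc2ccccc2)cc(OCc2ccccc2)c(CCC(=O)OC)c1OCc1ccccc1
F6 | step 6 | [2,4,6-tris(benzyloxy)-1,3-phenylene]bis(1-methoxyprop-1-ene-3,1-diyl) tetraethyl bis(phosphate) | CCOP(=O)(OCC)OC(OC)=CCc1c(OCc2ccccc2)cc(OCc2ccccc2)c(CC=C(OC)OP(=O)(OCC)OCC)c1OCc1ccccc1
F7 | step 12 | 1,3,5-tris(benzyloxy)-2-bromo-4,6-bis{[2,4-bis(benzyloxy)-3-bromo-6-methoxy-5-methylphenyl]methyl}benzene | COc1c(C)c(OCc2ccccc2)c(Br)c(OCc2ccccc2)c1Cc1c(OCc2ccccc2)c(Br)c(OCc2ccccc2)c(Cc2c(OCc3ccccc3)c(Br)c(OCc3ccccc3)c(C)c2OC)c1OCc1ccccc1
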